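## Structural features

Kuwanon B is a flavone: ring A (benzene C4a–C8a with OH on C5 and C7) is fused to ring C (the γ-pyranone O1–C2=C3–C4(=O)), and ring B hangs on C2 through C1'. C3 carries a 3-methylbut-2-enyl (prenyl) chain, so the C2=C3 double bond is fully substituted. Ring B is a 1,2,3,4-tetrasubstituted benzene: C1' (to C2), C2' (free OH), C3' (bonded to the vinylic carbon of a 2,2-dimethyl-2H-pyran) and C4' (bonded to the pyran oxygen). It is therefore an angular 5-hydroxy-2,2-dimethyl-2H-chromen-6-yl unit. The molecule has no stereocentre, so the problem is one of regiochemistry and chemoselectivity only. Fragile groups are the chromene alkene and the prenyl alkene (acid, electrophiles, oxidants), the three free phenols, and the 2'-OH, which can cyclise onto the neighbouring prenyl group under acidic or oxidative conditions. The real difficulty has three parts: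
- the C2–C1' bond between a fully substituted vinylogous-ester carbon and a ring B carbon flanked by an oxygenated carbon;
- placing the pyran on C3'/C4' rather than C4'/C5', while keeping O2' from competing with the ring A oxygen when ring C is closed (a 1,3-diketone precursor can close on either phenol);
- freeing the phenols without acid.

The feature exploited is that C2'(O)–C3'–C4'(O) of ring B is the O=C–C–C=O unit of a cyclohexane-1,3-dione, with C1' as its α'-carbon. Ring B can therefore be carried as a cyclohexenone in which C1' is an enolate carbon and O2' is a ketone oxygen, and be aromatised late. In one sentence: the C2–C1' bond is made by addition–elimination of the α'-enolate of the cyclohexenone-stage ring B (13) at C2 of a 2-sulfonylchromone (9), and ring B is aromatised afterwards.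

## Logic of the disconnections

22 to 21. The O–H bonds at O5 and O7 are traced back to two O–allyl bonds. The enolate chemistry upstream tolerates no acidic OH on ring A, and allyl ethers can be removed under neutral conditions. The forward step must leave the C-prenyl group and the chromene alkene alone and must not transfer allyl to a ring A carbon.

21 to 16. Ring B is dearomatised by removing the C1'=C6' unsaturation, so that C2' becomes a ketone carbon and C1' an sp3 carbon. This turns O2' into a carbonyl that cannot close ring C or attack the prenyl group, and makes C1' enolisable. The forward step must dehydrogenate one C–C bond next to a ketone in the presence of three kinds of alkene and must avoid free-phenol oxidation.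

16 to 13 and 9 (key). The C2–C1' bond is cut. C1' is the α'-carbon of a vinylogous ester and so a natural enolate carbon. C2 is a vinylogous acyl carbon and so a natural electrophile once it bears a nucleofuge. The cut gives two fragments of similar size, with ring C already closed and the prenyl group already on C3, so no question remains about which oxygen closes ring C. The forward step needs α' (not γ) enolisation of 13, attack by carbon at C2 (not C4) of 9, and a leaving group that departs from the adduct.

13 to 10 and 11. The C3'–C(vinyl) bond and the O–CMe2 bond of the pyran are cut. Because 10 is symmetric, only one 2H-pyran can form and the angular ring B pattern follows without any selectivity problem. The forward step is a condensation followed by a six-electron ring closure through oxygen.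

9 to 7. The two S–O bonds are cut. The ring synthesis delivers a sulfide, and the sulfone is the nucleofuge the key step needs. The oxidant must prefer sulfur to the trisubstituted prenyl alkene.

7 to 5. The O1–C2 and C2–C3 bonds of ring C and the S–CH3 bond are cut, so C2 arrives as a one-carbon dithio unit at the carboxylic oxidation level. Ring C is closed and armed with its leaving group in one operation. The α-carbon of 5 must be doubly functionalised, and the ortho phenoxide must close the ring before it is alkylated.

5 to 2 and 3. The bond between the α-carbon of the aryl ketone (future C3) and the prenyl CH2 is cut. The forward step is a mono-C-alkylation of a phenoxide–enolate dianion at carbon.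

2 to 1. Two O–allyl bonds are cut. The hydroxyl hydrogen-bonded to the acetyl group is left free and later becomes O1.

## Other disconnections considered

Alternative 1: The first that comes to mind, a Baker–Venkataraman sequence.
- Cut: C2–C3 and O1–C2 of ring C.
- Forward key step: the free phenol of 5 is acylated with the aromatic ring B acid A1 (2'-O as methoxymethyl ether) to give ester A2. Base shifts the acyl group from O to the α-carbon to give 1,3-diketone A3, and acid closes ring C.
- Ground for preferring the chosen plan:
  - A1 must be built on a resorcinol-type arene, where the pyran has to be steered to the carbon between the two oxygens and one of two phenols then protected selectively.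
  - The acyl shift must form a C–C bond at a secondary, prenyl-bearing enolate carbon next to a di-ortho-substituted aryl ketone.
  - A3 closes correctly only while the 2'-O group survives.
  - The acid that closes ring C and removes the methoxymethyl group is the reagent class that the prenyl/2'-OH/chromene array tolerates least.
  - The chosen plan needs no 2'-O protecting group and no acid, and takes the ring B pattern from symmetry in fewer steps.

Alternative 2: The same bond with ring B already aromatic.
- Cut: C2–C1'.
- Forward key step: Liebeskind–Srogl coupling of thioether 7 with boronic acid A4 (Pd(PPh3)4 as the zerovalent palladium source, CuTC = Cu(O2C-C4H3S)) to give the 2'-O-protected flavone A5.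
- Ground for preferring the chosen plan:
  - A4 requires an aromatic chromene whose angular regiochemistry and C6 (not C8) metalation must each be won.
  - An ortho-alkoxy, electron-rich boronic acid is prone to protodeboronation.
  - Zerovalent palladium ionises aryl allyl ethers, so the ring A protecting groups would have to change.
  - A 2'-O protecting group must again be removed at the end.
  - The enolate route forms the same bond without a metal, and the 2'-oxygen is masked by the oxidation level of the ring.

Alternative 3: Alkyne route with late prenylation.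
- Cut: O1–C2 and C3–C(prenyl).
- Forward key step: iodocyclisation (ICl) of ynone A6 with loss of a methyl group gives 3-iodoflavone A7, followed by prenyl cross-coupling at C3.
- Ground for preferring the chosen plan:
  - Electrophilic iodine meets the electron-rich chromene alkene before or beside the alkyne.
  - Six-membered closure must beat five-membered (aurone) closure.
  - The prenyl transfer can deliver the 1,1-dimethylallyl isomer.
  - Ring A must be carried as methyl ethers, whose cleavage needs boron trihalides that the prenyl and chromene groups do not survive.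
  - The chosen plan has the prenyl group in place from the second step and never exposes the alkenes to a halonium source.

Key step: step 6

Assumption: 1, 3, 10 and 11 are taken as commercial. Intermediates 8, 15, 16, 18 and 19 contain stereocentres that form without control (racemates or diastereomer mixtures) and are all destroyed before 21, so their SMILES carry no stereodescriptors; the target has no stereocentre.

## Route

Step 1
Reactants: 1 2',4',6'-trihydroxyacetophenone
Product: 2 1-[2-hydroxy-4,6-bis(prop-2-enyloxy)phenyl]ethanone
Conditions: allyl bromide (2.1 equiv), K2CO3 (2.5 equiv), acetone, reflux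
Reagents that add atoms: allyl bromide C=CCBr
Why: Williamson O-alkylation; the hydroxyl that is hydrogen-bonded to the acetyl carbonyl is the least nucleophilic and should stay free when two equivalents of bromide are used, as is usual for phloroacetophenone.

Step 2
Reactants: 2 1-[2-hydroxy-4,6-bis(prop-2-enyloxy)phenyl]ethanone; 3 1-bromo-3-methylbut-2-ene
Product: 5 1-[2-hydroxy-4,6-bis(prop-2-enyloxy)phenyl]-5-methylhex-4-en-1-one, via dilithium dianion 4 (not isolated)
Conditions: LDA (2.2 equiv), THF, −78 → −20 °C; then 3 (1.0 equiv), −78 → 0 °C; aq. NH4Cl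
Reagents that add atoms: none
Why: Alkylation of the phenoxide–enolate dianion of an o-hydroxyacetophenone takes place at the enolate carbon, the more basic and less chelated site; the primary allylic bromide reacts by SN2 at CH2, so the prenyl group should arrive unrearranged.

Step 3
Reactants: 5 1-[2-hydroxy-4,6-bis(prop-2-enyloxy)phenyl]-5-methylhex-4-en-1-one
Product: 7 3-(3-methylbut-2-enyl)-2-(methylsulfanyl)-5,7-bis(prop-2-enyloxy)-4H-chromen-4-one, via ketene dithioacetal 6 (not isolated)
Conditions: t-BuOK (3.2 equiv), CS2 (1.3 equiv), THF, 0 °C → rt; then MeI (2.2 equiv), 0 °C → rt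
Reagents that add atoms: carbon disulfide S=C=S; iodomethane CI
Why: α-Oxoketene dithioacetal formation followed by intramolecular addition–elimination, the annulation used to make 2-alkylthio-isoflavones from deoxybenzoins: the enolate adds to CS2, double S-methylation gives 6, and the ortho phenoxide displaces one methanethiolate in a six-membered closure. C2 is thereby installed at the carboxylic oxidation level with a latent leaving group.

Step 4
Reactants: 7 3-(3-methylbut-2-enyl)-2-(methylsulfanyl)-5,7-bis(prop-2-enyloxy)-4H-chromen-4-one
Product: 9 3-(3-methylbut-2-enyl)-2-(methylsulfonyl)-5,7-bis(prop-2-enyloxy)-4H-chromen-4-one, via sulfoxide 8 (not isolated)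
Conditions: 30% aq. H2O2 (5 equiv), (NH4)6Mo7O24·4H2O (10 mol%), EtOH, 0 °C → rt
Reagents that add atoms: hydrogen peroxide OO
Why: Molybdate-catalysed peroxide oxidation of a sulfide to the sulfone through the sulfoxide; the peroxomolybdate transfers oxygen readily to sulfur but is a poor epoxidant of unfunctionalised alkenes, which is why it is the standard choice for this oxidation beside trisubstituted alkenes.

Step 5
Reactants: 10 cyclohexane-1,3-dione; 11 3-methylbut-2-enal
Product: 13 2,2-dimethyl-7,8-dihydro-2H-chromen-5(6H)-one, via Knoevenagel dienedione 12 (not isolated)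
Conditions: ethylenediammonium diacetate (10 mol%), MeOH, rt
Reagents that add atoms: none
Why: Formal [3+3] annulation: Knoevenagel condensation gives the 1-oxatriene 12, which closes by thermal oxa-6π electrocyclisation. Because 10 is symmetric its two carbonyl oxygens are equivalent and only one 2H-pyran can form, which fixes the angular ring B pattern.

Step 6
Reactants: 13 2,2-dimethyl-7,8-dihydro-2H-chromen-5(6H)-one; 9 3-(3-methylbut-2-enyl)-2-(methylsulfonyl)-5,7-bis(prop-2-enyloxy)-4H-chromen-4-one
Product: 16 rac-2-(2,2-dimethyl-5-oxo-5,6,7,8-tetrahydro-2H-chromen-6-yl)-3-(3-methylbut-2-enyl)-5,7-bis(prop-2-enyloxy)-4H-chromen-4-one, via lithium enolate 14 (not isolated), via sulfonyl adduct 15 (not isolated)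
Conditions: 13 (2.1 equiv), LDA (2.05 equiv), THF, −78 °C; then 9 (1.0 equiv) in THF, −78 → −20 °C; aq. NH4Cl
Reagents that add atoms: none
Why: LDA removes the kinetically favoured α'-proton (C6) of the vinylogous ester 13 to give the cross-conjugated lithium enolate 14. Its carbon terminus adds to C2 of 9, the β-carbon of the chromone enone that is further activated by the geminal sulfonyl group, to give the chromanone enolate 15, and expulsion of methanesulfinate (E1cB) restores the pyranone and delivers 16. The closest known reaction type is nucleophilic vinylic substitution (addition–elimination) by carbanions on 2-sulfinyl- and 2-sulfonyl-chromones and on β-sulfonyl enones. No ring is closed in this step; it forms the C2–C1' bond and leaves ring B one dehydrogenation away from the arene. The new stereocentre (C6 of the cyclohexenone, the future C1') is formed without control and needs none, because it is enolisable and becomes an sp2 carbon in step 7. Three selectivities are needed: α' rather than γ (C8) enolisation, secured by kinetic deprotonation at −78 °C; attack at C2 rather than C4, secured by the vinylogous-ester character of the C4 carbonyl, its shielding by the 5-O-allyl group and the nucleofuge on C2; and C- rather than O-attack, favoured for a lithium enolate in THF. Because 16 is more acidic than 13, a second equivalent of 14 is consumed as base and 13 is recovered from it.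

Step 7
Reactants: 16 rac-2-(2,2-dimethyl-5-oxo-5,6,7,8-tetrahydro-2H-chromen-6-yl)-3-(3-methylbut-2-enyl)-5,7-bis(prop-2-enyloxy)-4H-chromen-4-one
Product: 21 2-(5-hydroxy-2,2-dimethyl-2H-chromen-6-yl)-3-(3-methylbut-2-enyl)-5,7-bis(prop-2-enyloxy)-4H-chromen-4-one, via lithium enolate 17 (not isolated), via selenide 18 (not isolated), via selenoxide 19 (not isolated), via dienone 20 (not isolated)
Conditions: LiHMDS (1.1 equiv), THF, −78 °C; PhSeCl (1.05 equiv), −78 °C; then mCPBA (1.0 equiv), CH2Cl2, −78 °C; i-Pr2NH, −78 °C → rt
Reagents that add atoms: none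
Why: α-Selenenylation of the doubly stabilised enolate 17 at C6, then selenoxide syn-elimination (the only syn β-hydrogens are on C7), gives the cross-conjugated dienone 20, the keto tautomer of the phenol, which aromatises by amine-catalysed enolisation. One equivalent of peracid at −78 °C should oxidise selenium much faster than any alkene, and the new 2'-OH is never exposed to an oxidant.

Step 8
Reactants: 21 2-(5-hydroxy-2,2-dimethyl-2H-chromen-6-yl)-3-(3-methylbut-2-enyl)-5,7-bis(prop-2-enyloxy)-4H-chromen-4-one
Product: 22 Kuwanon B, 5,7-dihydroxy-2-(5-hydroxy-2,2-dimethyl-2H-chromen-6-yl)-3-(3-methylbut-2-enyl)-4H-chromen-4-one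
Conditions: Pd(PPh3)4 (5 mol%), morpholine (10 equiv), THF, rt, argon, dark
Reagents that add atoms: none
Why: Tsuji–Trost-type deallylation: zerovalent palladium ionises the two aryl allyl ethers to phenoxides and a π-allyl complex that is intercepted by morpholine. The C-prenyl group and the chromene alkene carry no leaving group and should be inert, and the neutral conditions spare the acid-labile 2'-OH/prenyl/chromene array.

## Compound list

1 | 2',4',6'-trihydroxyacetophenone | CC(=O)c1c(O)cc(O)cc1O | starting material
2 | 1-[2-hydroxy-4,6-bis(prop-2-enyloxy)phenyl]ethanone | CC(=O)c1c(O)cc(OCC=C)cc1OCC=C | intermediate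
3 | 1-bromo-3-methylbut-2-ene (prenyl bromide) | CC(C)=CCBr | starting material
4 | dilithium 2-(1-oxidoethenyl)-3,5-bis(prop-2-enyloxy)phenolate (dianion of 2) | [Li+].[Li+].C=C([O-])c1c([O-])cc(OCC=C)cc1OCC=C | intermediate
5 | 1-[2-hydroxy-4,6-bis(prop-2-enyloxy)phenyl]-5-methylhex-4-en-1-one | CC(C)=CCCC(=O)c1c(O)cc(OCC=C)cc1OCC=C | intermediate
6 | 2-[bis(methylsulfanyl)methylidene]-1-[2-hydroxy-4,6-bis(prop-2-enyloxy)phenyl]-5-methylhex-4-en-1-one | CSC(SC)=C(CC=C(C)C)C(=O)c1c(O)cc(OCC=C)cc1OCC=C | intermediate
7 | 3-(3-methylbut-2-enyl)-2-(methylsulfanyl)-5,7-bis(prop-2-enyloxy)-4H-chromen-4-one | CSc1oc2cc(OCC=C)cc(OCC=C)c2c(=O)c1CC=C(C)C | intermediate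
8 | rac-3-(3-methylbut-2-enyl)-2-(methylsulfinyl)-5,7-bis(prop-2-enyloxy)-4H-chromen-4-one | CS(=O)c1oc2cc(OCC=C)cc(OCC=C)c2c(=O)c1CC=C(C)C | intermediate
9 | 3-(3-methylbut-2-enyl)-2-(methylsulfonyl)-5,7-bis(prop-2-enyloxy)-4H-chromen-4-one | CS(=O)(=O)c1oc2cc(OCC=C)cc(OCC=C)c2c(=O)c1CC=C(C)C | intermediate
10 | cyclohexane-1,3-dione | O=C1CCCC(=O)C1 | starting material
11 | 3-methylbut-2-enal | CC(C)=CC=O | starting material
12 | 2-(3-methylbut-2-enylidene)cyclohexane-1,3-dione | CC(C)=CC=C1C(=O)CCCC1=O | intermediate
13 | 2,2-dimethyl-7,8-dihydro-2H-chromen-5(6H)-one | CC1(C)C=CC2=C(CCCC2=O)O1 | intermediate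
14 | lithium 2,2-dimethyl-7,8-dihydro-2H-chromen-5-olate | [Li+].[O-]C1=CCCC2=C1C=CC(C)(C)O2 | intermediate
15 | lithium enolate of 2-(2,2-dimethyl-5-oxo-5,6,7,8-tetrahydro-2H-chromen-6-yl)-3-(3-methylbut-2-enyl)-2-(methylsulfonyl)-5,7-bis(prop-2-enyloxy)chroman-4-one (diastereomer mixture) | [Li+].CC(C)=CCC1=C([O-])c2c(OCC=C)cc(OCC=C)cc2OC1(C3CCC4=C(C=CC(C)(C)O4)C3=O)S(C)(=O)=O | intermediate
16 | rac-2-(2,2-dimethyl-5-oxo-5,6,7,8-tetrahydro-2H-chromen-6-yl)-3-(3-methylbut-2-enyl)-5,7-bis(prop-2-enyloxy)-4H-chromen-4-one | CC(C)=CCc1c(C2CCC3=C(C=CC(C)(C)O3)C2=O)oc2cc(OCC=C)cc(OCC=C)c2c1=O | intermediate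
17 | lithium 2,2-dimethyl-6-[3-(3-methylbut-2-enyl)-4-oxo-5,7-bis(prop-2-enyloxy)-4H-chromen-2-yl]-7,8-dihydro-2H-chromen-5-olate (enolate of 16) | [Li+].CC(C)=CCc1c(C2=C([O-])C3=C(CC2)OC(C)(C)C=C3)oc2cc(OCC=C)cc(OCC=C)c2c1=O | intermediate
18 | rac-2-[2,2-dimethyl-5-oxo-6-(phenylselanyl)-5,6,7,8-tetrahydro-2H-chromen-6-yl]-3-(3-methylbut-2-enyl)-5,7-bis(prop-2-enyloxy)-4H-chromen-4-one | CC(C)=CCc1c(C2([Se]c3ccccc3)CCC3=C(C=CC(C)(C)O3)C2=O)oc2cc(OCC=C)cc(OCC=C)c2c1=O | intermediate
19 | 2-[2,2-dimethyl-5-oxo-6-(phenylseleninyl)-5,6,7,8-tetrahydro-2H-chromen-6-yl]-3-(3-methylbut-2-enyl)-5,7-bis(prop-2-enyloxy)-4H-chromen-4-one (diastereomer mixture) | CC(C)=CCc1c(C2([Se](=O)c3ccccc3)CCC3=C(C=CC(C)(C)O3)C2=O)oc2cc(OCC=C)cc(OCC=C)c2c1=O | intermediate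
20 | 2-(2,2-dimethyl-5-oxo-5,8-dihydro-2H-chromen-6-yl)-3-(3-methylbut-2-enyl)-5,7-bis(prop-2-enyloxy)-4H-chromen-4-one | CC(C)=CCc1c(C2=CCC3=C(C=CC(C)(C)O3)C2=O)oc2cc(OCC=C)cc(OCC=C)c2c1=O | intermediate
21 | 2-(5-hydroxy-2,2-dimethyl-2H-chromen-6-yl)-3-(3-methylbut-2-enyl)-5,7-bis(prop-2-enyloxy)-4H-chromen-4-one | CC(C)=CCc1c(-c2ccc3c(c2O)C=CC(C)(C)O3)oc2cc(OCC=C)cc(OCC=C)c2c1=O | intermediate
22 | Kuwanon B, 5,7-dihydroxy-2-(5-hydroxy-2,2-dimethyl-2H-chromen-6-yl)-3-(3-methylbut-2-enyl)-4H-chromen-4-one | CC(C)=CCc1c(-c2ccc3c(c2O)C=CC(C)(C)O3)oc2cc(O)cc(O)c2c1=O | target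

## Step count and least certain steps

Total steps: 8. Longest linear sequence: 7 steps (1, 2, 3, 4, 6, 7, 8); step 5 makes the second fragment in one step.

Step 6 (key step).
- What may go wrong: proton transfer from the S-methyl group of 9 to the basic enolate instead of addition; attack at the C4 carbonyl; or slow addition at the hindered, prenyl-flanked C2, so that the sulfone is consumed by the base. All three follow from using a hard, basic lithium enolate where stabilised carbanions are the usual partners.
- Fallback (sets out from 13 and 9, returns at 16): 13 is converted with LDA and Me3SiCl into 2,2-dimethyl-5-(trimethylsilyloxy)-7,8-dihydro-2H-chromene F1. F1 is added to 9 in CH2Cl2 at −78 °C with Me3SiOTf. O-Silylation of the chromone carbonyl gives a 4-silyloxybenzopyrylium ion, the neutral silyl enol ether attacks it at C2 (Mukaiyama–Michael type), and loss of methanesulfinate and of the silyl groups on work-up gives 16. The union is thus moved from an anionic to a cationic manifold with no base present.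

Step 4.
- What may go wrong: competing epoxidation of the prenyl alkene, or attack of ethanol or hydroperoxide at C2 of the newly formed, strongly electrophilic sulfone (solvolysis of the leaving group).
- Fallback (sets out from 5, returns at 16, and also bypasses step 3): condensation of 5 with N,N-dimethylformamide dimethyl acetal and ring closure should give 3-(3-methylbut-2-enyl)-5,7-bis(prop-2-enyloxy)-4H-chromen-4-one F2. Zincation of its only pyranone C–H (C2) with TMP2Zn·2MgCl2·2LiCl and quenching with iodine should give 2-iodo-3-(3-methylbut-2-enyl)-5,7-bis(prop-2-enyloxy)-4H-chromen-4-one F3. F3 takes the place of 9 in step 6, where enolate 14 displaces iodide by addition–elimination to give 16. No sulfur and no oxidant are used.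

Step 7.
- What may go wrong: slow or oxygen-selective selenenylation of the hindered, strongly delocalised enolate 17, or addition of the selenium electrophile or of benzeneselenenic acid to the prenyl, chromene or allyl alkenes.
- Fallback (sets out from 16, returns at 21): 16 is silylated with t-BuMe2SiOTf and Et3N to the dienol ether 2-[5-(tert-butyldimethylsilyloxy)-2,2-dimethyl-7,8-dihydro-2H-chromen-6-yl]-3-(3-methylbut-2-enyl)-5,7-bis(prop-2-enyloxy)-4H-chromen-4-one F4. Hydride abstraction with DDQ (1.05 equiv, CH2Cl2, 0 °C) aromatises the dihydroarene to the aryl silyl ether 2-[5-(tert-butyldimethylsilyloxy)-2,2-dimethyl-2H-chromen-6-yl]-3-(3-methylbut-2-enyl)-5,7-bis(prop-2-enyloxy)-4H-chromen-4-one F5. Bu4NF then gives 21. The phenol stays silylated while the quinone is present, which blocks oxidative cyclisation onto the prenyl group.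

Step 8.
- What may go wrong: carbon allylation of ring A (C6 or C8), because a phloroglucinol-type phenoxide is a carbon nucleophile toward the π-allyl palladium intermediate; or incomplete cleavage of the hydrogen-bonded 5-O-allyl ether.
- Fallback (sets out from 21, returns at 22): isomerisation of the two allyl ethers with hydrogen-activated [Ir(cod)(PMePh2)2]PF6 in THF, which should leave the trisubstituted alkenes alone, gives 2-(5-hydroxy-2,2-dimethyl-2H-chromen-6-yl)-3-(3-methylbut-2-enyl)-5,7-bis[(E)-prop-1-enyloxy]-4H-chromen-4-one F6. Brief hydrolysis of the enol ethers with dilute aqueous HCl in acetone at rt gives 22. No π-allyl species is formed.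

## Further compounds

F1 | step 6 | 2,2-dimethyl-5-(trimethylsilyloxy)-7,8-dihydro-2H-chromene | C[Si](C)(C)OC1=CCCC2=C1C=CC(C)(C)O2
F2 | step 4 | 3-(3-methylbut-2-enyl)-5,7-bis(prop-2-enyloxy)-4H-chromen-4-one | CC(C)=CCc1coc2cc(OCC=C)cc(OCC=C)c2c1=O
F3 | step 4 | 2-iodo-3-(3-methylbut-2-enyl)-5,7-bis(prop-2-enyloxy)-4H-chromen-4-one | CC(C)=CCc1c(I)oc2cc(OCC=C)cc(OCC=C)c2c1=O
F4 | step 7 | 2-[5-(tert-butyldimethylsilyloxy)-2,2-dimethyl-7,8-dihydro-2H-chromen-6-yl]-3-(3-methylbut-2-enyl)-5,7-bis(prop-2-enyloxy)-4H-chromen-4-one | CC(C)=CCc1c(C2=C(O[Si](C)(C)C(C)(C)C)C3=C(CC2)OC(C)(C)C=C3)oc2cc(OCC=C)cc(OCC=C)c2c1=O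
F5 | step 7 | 2-[5-(tert-butyldimethylsilyloxy)-2,2-dimethyl-2H-chromen-6-yl]-3-(3-methylbut-2-enyl)-5,7-bis(prop-2-enyloxy)-4H-chromen-4-one | CC(C)=CCc1c(-c2ccc3OC(C)(C)C=Cc3c2O[Si](C)(C)C(C)(C)C)oc2cc(OCC=C)cc(OCC=C)c2c1=O
F6 | step 8 | 2-(5-hydroxy-2,2-dimethyl-2H-chromen-6-yl)-3-(3-methylbut-2-enyl)-5,7-bis[(E)-prop-1-enyloxy]-4H-chromen-4-one | CC(C)=CCc1c(-c2ccc3c(c2O)C=CC(C)(C)O3)oc2cc(O/C=C/C)cc(O/C=C/C)c2c1=O
A1 | alternative 1 | 5-(methoxymethoxy)-2,2-dimethyl-2H-chromene-6-carboxylic acid | COCOc1c(C(O)=O)ccc2OC(C)(C)C=Cc12
A2 | alternative 1 | 2-(5-methylhex-4-enoyl)-3,5-bis(prop-2-enyloxy)phenyl 5-(methoxymethoxy)-2,2-dimethyl-2H-chromene-6-carboxylate | CC(C)=CCCC(=O)c1c(OC(=O)c2ccc3OC(C)(C)C=Cc3c2OCOC)cc(OCC=C)cc1OCC=C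
A3 | alternative 1 | rac-1-[2-hydroxy-4,6-bis(prop-2-enyloxy)phenyl]-3-[5-(methoxymethoxy)-2,2-dimethyl-2H-chromen-6-yl]-2-(3-methylbut-2-enyl)propane-1,3-dione | CC(C)=CCC(C(=O)c1c(O)cc(OCC=C)cc1OCC=C)C(=O)c1ccc2OC(C)(C)C=Cc2c1OCOC
A4 | alternative 2 | [5-(methoxymethoxy)-2,2-dimethyl-2H-chromen-6-yl]boronic acid | COCOc1c(B(O)O)ccc2OC(C)(C)C=Cc12
A5 | alternative 2 | 2-[5-(methoxymethoxy)-2,2-dimethyl-2H-chromen-6-yl]-3-(3-methylbut-2-enyl)-5,7-bis(prop-2-enyloxy)-4H-chromen-4-one | CC(C)=CCc1c(-c2ccc3OC(C)(C)C=Cc3c2OCOC)oc2cc(OCC=C)cc(OCC=C)c2c1=O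
A6 | alternative 3 | 3-[5-(methoxymethoxy)-2,2-dimethyl-2H-chromen-6-yl]-1-(2,4,6-trimethoxyphenyl)prop-2-yn-1-one | COc1cc(OC)c(C(=O)C#Cc2ccc3OC(C)(C)C=Cc3c2OCOC)c(OC)c1
A7 | alternative 3 | 3-iodo-5,7-dimethoxy-2-[5-(methoxymethoxy)-2,2-dimethyl-2H-chromen-6-yl]-4H-chromen-4-one | COCOc1c(-c2oc3cc(OC)cc(OC)c3c(=O)c2I)ccc2OC(C)(C)C=Cc12
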